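**Retrosynthetic overview**
- Last bond: the ring B aryl–prenyl C–C bond, by Stille coupling of an aryl bromide. It is placed last because the side-chain olefin would not survive the two acid steps.
- Key step: the dihydropyran ring (ring C) is grown onto the fully unprotected bromo-dihydrochalcone in one flask. A dimethylallyl cation C-prenylates ring A and the flanking phenol then closes the ring, which copies prenyl transfer followed by cyclase-type ring closure.
- The dihydrochalcone is cut at the aryl–C(=O) bond (Friedel–Crafts acylation of phloroglucinol). The arylpropanoic acid is cut at Cα–Cβ (reductive Knoevenagel of a brominated isovanillin-type aldehyde with Meldrum's acid).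
- Ring order: rings A and B are bought as arenes; ring C is the only ring formed, in the third step.

Assumption: the target SMILES has no stereocentre and no stereogenic double bond, so it is achiral and needs no enantiocontrol; aldehyde 1 is taken as a catalogue building block.

**Route**

Step 1
Reactants: 1 3-bromo-5-hydroxy-4-methoxybenzaldehyde; 2 Meldrum's acid (2,2-dimethyl-1,3-dioxane-4,6-dione)
Product: 5 3-(3-bromo-5-hydroxy-4-methoxyphenyl)propanoic acid, via arylidene Meldrum's acid 3 (not isolated), via benzyl Meldrum's acid 4 (not isolated)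
Conditions: HCO2H/Et3N (5:2), 95 °C, 4 h; then 1 M HCl
Reagents that add atoms: Meldrum's acid (compound 2), CC1(C)OC(=O)CC(=O)O1; water (made in the condensation, can supply one carboxyl oxygen on ring hydrolysis), O
Why: Domino Knoevenagel condensation, formate conjugate transfer hydrogenation of the very electrophilic arylidene 3, then hydrolysis and decarboxylation of 4 (reductive Knoevenagel in triethylammonium formate); the aryl bromide, phenol and methyl ether are inert to formate without a transition metal, and no stereocentre is formed.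

Step 2
Reactants: 5 3-(3-bromo-5-hydroxy-4-methoxyphenyl)propanoic acid; 6 phloroglucinol (anhydrous, 1.5 equiv)
Product: 7 3-(3-bromo-5-hydroxy-4-methoxyphenyl)-1-(2,4,6-trihydroxyphenyl)propan-1-one
Conditions: BF3·OEt2 (as solvent), 85 °C, 2 h; then aq NaOAc, 20 °C
Reagents that add atoms: phloroglucinol (compound 6), Oc1cc(O)cc(O)c1
Why: Friedel–Crafts acylation of the most electron-rich arene by the BF3-activated free acid (the classical phloretin-type synthesis); phloroglucinol is symmetric so only one mono-ketone can form, the first acyl group deactivates ring A against a second acylation, the bromine-deactivated ring B does not compete, and no stereocentre is formed.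

Step 3
Reactants: 7 3-(3-bromo-5-hydroxy-4-methoxyphenyl)-1-(2,4,6-trihydroxyphenyl)propan-1-one; 8 2-methylbut-3-en-2-ol (1.1 equiv, added over 2 h)
Product: 10 3-(3-bromo-5-hydroxy-4-methoxyphenyl)-1-(5,7-dihydroxy-2,2-dimethyl-3,4-dihydro-2H-chromen-6-yl)propan-1-one, via C-prenyl dihydrochalcone 9 (not isolated)
Conditions: BF3·OEt2 (0.3 equiv), dioxane, 20 °C, 3 h; then TsOH·H2O (0.2 equiv), 80 °C, 2 h
Reagents that add atoms: 2-methylbut-3-en-2-ol (compound 8), CC(C)(O)C=C
Why: Acid ionises 8 to the dimethylallyl cation (the laboratory counterpart of dimethylallyl diphosphate), which C-alkylates the only strongly nucleophilic C–H of 7 (C-3' of ring A, equivalent to C-5'; Friedel–Crafts prenylation), and the ortho-prenylphenol 9 then undergoes Markovnikov protonation and 6-endo cycloetherification (intramolecular hydroalkoxylation) through the free 4'-hydroxyl in preference to a carbonyl-chelated ortho-hydroxyl to give the 6-acyl chroman 10; the aryl bromide, ketone and methyl ether are inert and no stereocentre is formed.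

Step 4
Reactants: 10 3-(3-bromo-5-hydroxy-4-methoxyphenyl)-1-(5,7-dihydroxy-2,2-dimethyl-3,4-dihydro-2H-chromen-6-yl)propan-1-one; 11 tributyl(3-methylbut-2-en-1-yl)stannane (2 equiv)
Product: 12 1-(5,7-dihydroxy-2,2-dimethyl-3,4-dihydro-2H-chromen-6-yl)-3-[3-hydroxy-4-methoxy-5-(3-methylbut-2-en-1-yl)phenyl]propan-1-one (target)
Conditions: Pd(PPh3)4 (5 mol %), degassed DMF, 95 °C, 12 h; KF work-up
Reagents that add atoms: tributyl(3-methylbut-2-en-1-yl)stannane (compound 11), CCCC[Sn](CCCC)(CCCC)CC=C(C)C
Why: Stille cross-coupling under neutral conditions, which tolerates the three free phenols and the ketone; reductive elimination from the allyl–palladium intermediate at its less hindered terminus gives the linear prenyl group, the chroman is untouched, and no stereocentre is formed.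

**Compound list**
1 | 3-bromo-5-hydroxy-4-methoxybenzaldehyde | COc1c(O)cc(C=O)cc1Br | starting material
2 | Meldrum's acid (2,2-dimethyl-1,3-dioxane-4,6-dione) | CC1(C)OC(=O)CC(=O)O1 | starting material
3 | 5-(3-bromo-5-hydroxy-4-methoxybenzylidene)-2,2-dimethyl-1,3-dioxane-4,6-dione | COc1c(O)cc(C=C2C(=O)OC(C)(C)OC2=O)cc1Br | intermediate (not isolated)
4 | 5-(3-bromo-5-hydroxy-4-methoxybenzyl)-2,2-dimethyl-1,3-dioxane-4,6-dione | COc1c(O)cc(CC2C(=O)OC(C)(C)OC2=O)cc1Br | intermediate (not isolated)
5 | 3-(3-bromo-5-hydroxy-4-methoxyphenyl)propanoic acid | COc1c(O)cc(CCC(=O)O)cc1Br | intermediate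
6 | phloroglucinol (benzene-1,3,5-triol) | Oc1cc(O)cc(O)c1 | starting material
7 | 3-(3-bromo-5-hydroxy-4-methoxyphenyl)-1-(2,4,6-trihydroxyphenyl)propan-1-one | COc1c(O)cc(CCC(=O)c2c(O)cc(O)cc2O)cc1Br | intermediate
8 | 2-methylbut-3-en-2-ol | CC(C)(O)C=C | starting material
9 | 3-(3-bromo-5-hydroxy-4-methoxyphenyl)-1-[2,4,6-trihydroxy-3-(3-methylbut-2-en-1-yl)phenyl]propan-1-one | COc1c(O)cc(CCC(=O)c2c(O)cc(O)c(CC=C(C)C)c2O)cc1Br | intermediate (not isolated)
10 | 3-(3-bromo-5-hydroxy-4-methoxyphenyl)-1-(5,7-dihydroxy-2,2-dimethyl-3,4-dihydro-2H-chromen-6-yl)propan-1-one | COc1c(O)cc(CCC(=O)c2c(O)cc3c(c2O)CCC(C)(C)O3)cc1Br | intermediate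
11 | tributyl(3-methylbut-2-en-1-yl)stannane | CCCC[Sn](CCCC)(CCCC)CC=C(C)C | starting material
12 | 1-(5,7-dihydroxy-2,2-dimethyl-3,4-dihydro-2H-chromen-6-yl)-3-[3-hydroxy-4-methoxy-5-(3-methylbut-2-en-1-yl)phenyl]propan-1-one | COc1c(O)cc(CCC(=O)c2c(O)cc3c(c2O)CCC(C)(C)O3)cc1CC=C(C)C | target

**Step count**
Total steps: 4. Longest linear sequence: 4 (1 → 5 → 7 → 10 → 12).

**Steps most likely to fail**

Step 3 (highest risk). Ring closure can also go through an ortho-hydroxyl and give the 8-acyl chroman isomer. The preference for the 4'-hydroxyl is an expectation, not a secured result. The remaining ring A C–H can take a second C5 unit, so the reaction should be stopped short of full conversion and 7 recycled. Fallback, from 7 back to 10: the most acidic hydroxyl of 7 (4'-OH, para to the ketone) is alkylated with 3-chloro-3-methylbut-1-yne (1.05 equiv; K2CO3, KI, acetone, 55 °C) to give the 1,1-dimethylpropargyl aryl ether F1. Heating in xylene at 140 °C (aryl propargyl ether Claisen rearrangement, 1,5-hydrogen shift, oxa-6π electrocyclisation) gives the 2,2-dimethyl-2H-chromene F2. Its ring oxygen is necessarily the former 4'-oxygen, and ring A is symmetric, so only one chromene can form. Hydrogenation with H2 (1 atm) and RhCl(PPh3)3 (5 mol %) in benzene/EtOH at 40 °C saturates the chromene double bond without touching the aryl bromide and returns 10.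

Step 4. The electron-rich bromide on a triphenol may couple slowly. The phenols can protonate the allylstannane, and some branched 1,1-dimethylallyl product can form. Fallback, from 10 to 12: Suzuki–Miyaura allylation with allylboronic acid pinacol ester (Pd(OAc)2, SPhos, K3PO4, THF/H2O, 60 °C) gives the allyl arene F3, where no linear/branched question arises. Olefin cross-metathesis with excess 2-methylbut-2-ene and the second-generation Grubbs catalyst RuCl2(=CHPh)(PCy3)(H2IMes) (5 mol %) in CH2Cl2 at 40 °C then converts the allyl group into the prenyl group of 12, with loss of propene.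

Step 2. In hot BF3·OEt2 the acid 5 may cyclise onto its own ring B to an indanone, or phloroglucinol may be over-acylated or O-acylated. Fallback, from 1 back to 7, bypassing 5: Horner–Wadsworth–Emmons olefination of 1 with diethyl cyanomethylphosphonate (K2CO3, THF/H2O, 25 °C) gives the cinnamonitrile F4. Conjugate reduction with NaBH4 in pyridine/MeOH at reflux gives the arylpropanenitrile F5. Houben–Hoesch reaction of F5 with phloroglucinol 6 (ZnCl2, HCl gas, Et2O, 0 °C) precipitates the ketiminium chloride F6. This salt stops the reaction cleanly at mono-acylation and is hydrolysed in water at 100 °C to 7.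

**Further compounds**
F1 | step 3 | 3-(3-bromo-5-hydroxy-4-methoxyphenyl)-1-[2,6-dihydroxy-4-(2-methylbut-3-yn-2-yloxy)phenyl]propan-1-one | COc1c(O)cc(CCC(=O)c2c(O)cc(OC(C)(C)C#C)cc2O)cc1Br
F2 | step 3 | 3-(3-bromo-5-hydroxy-4-methoxyphenyl)-1-(5,7-dihydroxy-2,2-dimethyl-2H-chromen-6-yl)propan-1-one | COc1c(O)cc(CCC(=O)c2c(O)cc3c(c2O)C=CC(C)(C)O3)cc1Br
F3 | step 4 | 1-(5,7-dihydroxy-2,2-dimethyl-3,4-dihydro-2H-chromen-6-yl)-3-[3-hydroxy-4-methoxy-5-(prop-2-en-1-yl)phenyl]propan-1-one | COc1c(O)cc(CCC(=O)c2c(O)cc3c(c2O)CCC(C)(C)O3)cc1CC=C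
F4 | step 2 | (E)-3-(3-bromo-5-hydroxy-4-methoxyphenyl)prop-2-enenitrile | COc1c(O)cc(/C=C/C#N)cc1Br
F5 | step 2 | 3-(3-bromo-5-hydroxy-4-methoxyphenyl)propanenitrile | COc1c(O)cc(CCC#N)cc1Br
F6 | step 2 | 3-(3-bromo-5-hydroxy-4-methoxyphenyl)-1-(2,4,6-trihydroxyphenyl)propan-1-iminium chloride | COc1c(O)cc(CCC(=[NH2+])c2c(O)cc(O)cc2O)cc1Br.[Cl-]
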